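Uj.Dz came up in the zeta and delta runs side by side with Jy.Dz, so I took Uj and Jy for rivals catching the same Dz as it comes from Zo, and I looked for the one number that tells how that contest goes.

| flask | Zo | Uj | Jy | Ej | temperature | remark | time |
|---|---|---|---|---|---|---|---|
| zeta | 0.10 M | 4 equiv | 0.50 equiv | 7 mM | 5 °C | run made earlier |  |
| delta | 0.10 M | 4 equiv | 0.50 equiv | 11 mM | 22 °C | run made earlier |  |
| elm | 0.10 M | 4.00 equiv | 0.500 equiv | 5.00 mM | 35 °C |  | 40 h |
| birch | 0.10 M | 4.00 equiv | 0.500 equiv | 5.00 mM | 10 °C |  | 40 h |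
| alder | 0.10 M | 4.00 equiv | 0.500 equiv | 5.00 mM |  | at 35 °C until 12 h, from then on at 10 °C | 40 h |

| run | time / h | Uj.Dz / % | Jy.Dz / % |
|---|---|---|---|
| zeta | 8.00 | 4 | 5 |
| zeta | 25.0 | 8 | 7 |
| zeta | 48.0 | 19 | 13 |
| zeta | 72.0 | 20 | 13 |
| zeta | 120 | 25 | 16 |
| delta | 10.0 | 25 | 18 |
| delta | 20.0 | 33 | 24 |
| delta | 30.0 | 37 | 23 |
| delta | 40.0 | 36 | 25 |
| delta | 50.0 | 39 | 21 |

(each reading ± 2 percentage points)



- which flask leads in share of Uj.Dz in all that became Uj.Dz or Jy.Dz or Dz.Ej ("all alike" within 1.5 percentage points) (elm / birch / alder / all alike)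
- share of Uj.Dz in all that became Uj.Dz or Jy.Dz or Dz.Ej, elm
- share of Uj.Dz in all that became Uj.Dz or Jy.Dz or Dz.Ej, birch
- share of Uj.Dz in all that became Uj.Dz or Jy.Dz or Dz.Ej, alder

Over the last 3 delta readings, on average 54.0% of the Jy charge and 90.7% of the Uj charge were left. The logarithm of the first fraction over the logarithm of the second gave 6.29; this is the selectivity factor f, how much more readily each Jy catches than each Uj. The last zeta reading, at 5 °C against 22 °C, read 5.98, so within the scatter I held f fixed in all flasks.

In the first instants, with both charges whole, f gave Uj 56.0% of the catches. By the middle, at the delta amounts left, Jy had thinned and Uj took 68.1% of the new ones. At the end the sum counts: with the delta amounts left, Uj.Dz made 61.9% of the two products, and with half that Uj loss, Uj at 95.3%, it made 59.0%. The two cases stood 2.9 percentage points apart, against a margin of 1.5 points, so my reckoning did not make the flasks alike: it put ahead the flask that used more Uj. Dz.Ej was the correction, unseen in the readings: it could not pass the Ej charge, 5.00% of the Zo, and all of that would lower the smaller case to 50.9%. My range ran from there to 61.9%.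

The forecast said all alike, with 49.7% for elm, 49.4% for birch and 49.7% for alder, each within 45% to 54%, holding that “each Ej ends as Dz.Ej after a roughly fixed number of turnovers”. Its values stood below my lower end.

The flasks gave all alike: 59.0% for elm, 59.9% for birch, 59.0% for alder.

    Zo → Dz (k = 0.00880 /min, Ea = 96.0 kJ/mol)
    Uj + Dz → Uj.Dz (k = 2.40 /M/min, Ea = 48.0 kJ/mol)
    Jy + Dz → Jy.Dz (k = 18.0 /M/min, Ea = 54.0 kJ/mol)
    Dz + Ej → Dz.Ej (k = 0.550 /M/min, Ea = 65.0 kJ/mol)
    2 Zo → Zu (k = 0.0550 /M/min, Ea = 79.0 kJ/mol)
    (constants at 35 °C)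

After 40.0 h elm held 0.114% of the Zo as Dz.Ej, far less than the Ej charge allowed. Alder kept 90% of its Uj, and f turned that into a share of 62.0%, against the 59.0% it gave. The flask like alder but with 0.300 equiv of Jy kept 88% of its Uj; f turned that into 74.2%, and that flask gave 71.8%.

The earlier runs and the new flask come from a simulation with constants of no real substance, and the scatter is random.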